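The runs are calculated for an exercise.

A smaller charge of first nucleophile, 0.18 M in place of 0.300 M, makes the neighbour we hold beside Wednesday's flask. The neighbour keeps the other charges and the time of Wednesday's flask, and we ask where each ends, in fractions of the substrate charged.

- Wednesday's: substrate 0.20 M; first nucleophile 0.30 M; second nucleophile 0.18 M; the very flask that is asked about, followed so far
- flask: substrate 0.20 M; first nucleophile 0.300 M; second nucleophile 0.180 M; time 15 h

Wednesday's run (percent of the substrate charged)

| time / min | target / % | substrate / % |
|---|---|---|
| 4.00 | 1 | 100 |
| 12.0 | 6 | 97 |
| 20.0 | 3 | 97 |
| 30.0 | 6 | 90 |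
| 40.0 | 12 | 87 |
| 60.0 | 11 | 81 |
| 80.0 | 19 | 73 |

(scatter of a reading: 2 percentage points)

* concentration of target at 15 h, in M
* concentration of substrate at 15 h, in M
* concentration of other capture product at 15 h, in M

Wednesday's run reads 73% of its substrate at 80.0 min, so a first-order loss gives 2.94 h as the substrate half-life, the time in which the substrate falls to half of what it was. The 40.0 min reading gives 3.32 h, so we hold ours as a reading with a scatter of 2 percentage points behind it.

The time 15 h is longer than that half-life: it counts 5.11 half-lives, which leaves 2.90% of the substrate. We assume that neither nucleophile enters the substrate's loss, and this puts the same fraction in the neighbour. The two flasks should then part in the split: with 0.18 M of first nucleophile against the same 0.180 M of second nucleophile, we expect the neighbour to move toward other capture product.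

The forecast for Wednesday's flask gives 0.123 M of target, 0.012 M of substrate and 0.065 M of other capture product. Its substrate is 6.00% of the charge, more than our count leaves, and it weighs this: “If the nucleophiles take part in the rate step, their depletion slows the decay”.

Wednesday's flask ends with 70.1% target, 3.69% substrate and 26.1% other capture product, that is 0.140 M, 0.00738 M and 0.0522 M.

    substrate → intermediate (k = 0.220 h⁻¹)
    first nucleophile + intermediate → target (k = 46.0 M⁻¹ h⁻¹)
    second nucleophile + intermediate → other capture product (k = 25.0 M⁻¹ h⁻¹)

Substrate's turning into intermediate, with a half-life of 3.2 h, is the rate-limiting step against the captures at 0.050 h and 0.15 h with the nucleophiles as charged, and intermediate stands at 0.0786% at the end of Wednesday's flask. At 7.50 h our count gives 2.55 half-lives and 17.1% of the substrate, and Wednesday's flask holds 19.2%. The neighbour, for which our count gives the same 5.11 half-lives and 2.90%, ends with 3.69% substrate, 57.7% target and 38.4% other capture product.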